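Ring A (the cyclohexene; C1 quaternary, C2, C3, C4 bearing methyl, C5, C6 bearing the aryl) is disconnected at C1–CH3 and C6–aryl, and the C1 styryl arm is traced back to a C1–B bond. One palladium-catalysed three-component coupling of an achiral 4-methylcyclohexa-1,3-dienyl pinacol boronate, methyllithium and a MOM-protected bromophloroglucinol dimethyl ether adds methyl and aryl anti across C1=C6, sets both stereocentres and leaves the C4=C5 alkene and a tertiary boronic ester. The feature exploited is the trans relationship of the C1 methyl and C6 aryl on adjacent ring-A carbons. Boron is then exchanged for vinyl with retention, and the two coumarins are completed by Heck arylation and phenol annulation.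

Key step: step 5

Remark on the chemistry: ring A is numbered C1 (quaternary carbon), C2 and C3 (CH2), C4 (methyl-bearing sp2 carbon), C5 (sp2 CH), C6 (aryl-bearing CH), and all names use these locants. Commercial 1 is racemic, which does not matter because its stereocentre becomes sp2 in step 1.

Step 1
Reactants: 1 4-methylcyclohex-2-en-1-one (racemic)
Product: 2 4-methylcyclohexa-1,3-dien-1-yl trifluoromethanesulfonate
Conditions: Tf2O, 2,6-di-tert-butyl-4-methylpyridine, CH2Cl2, 0 °C → rt
Reagents that add atoms: trifluoromethanesulfonic anhydride, O=S(=O)(OS(=O)(=O)C(F)(F)F)C(F)(F)F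
Why: Enol triflate formation: O-triflation of the enone and removal of the γ-proton at C4 by the hindered pyridine should give the thermodynamically preferred through-conjugated dienyl triflate (as with steroidal 4-en-3-ones), which erases the stereocentre of racemic 1.

Step 2
Reactants: 2 4-methylcyclohexa-1,3-dien-1-yl trifluoromethanesulfonate; 3 bis(pinacolato)diboron
Product: 4 4,4,5,5-tetramethyl-2-(4-methylcyclohexa-1,3-dien-1-yl)-1,3,2-dioxaborolane
Conditions: PdCl2(PPh3)2 (3 mol %), PPh3, KOPh, toluene, 50 °C
Reagents that add atoms: none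
Why: Miyaura borylation: oxidative addition of the alkenyl triflate to zerovalent palladium, phenoxide-assisted transmetalation from 3 and reductive elimination should give the dienyl boronate at a temperature low enough to leave the 1,3-diene in place.

Step 3
Reactants: 5 3,5-dimethoxyphenol
Product: 6 1,3-dimethoxy-5-(methoxymethoxy)benzene
Conditions: MOMCl, i-Pr2NEt, CH2Cl2, 0 °C → rt
Reagents that add atoms: chloromethyl methyl ether, COCCl
Why: Williamson-type O-alkylation of the phenol by the reactive chloromethyl ether installs an acetal that survives organolithium reagents and directs the next metalation.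

Step 4
Reactants: 6 1,3-dimethoxy-5-(methoxymethoxy)benzene
Product: 8 2-bromo-1,5-dimethoxy-3-(methoxymethoxy)benzene, via aryllithium 7 (not isolated)
Conditions: n-BuLi, TMEDA, THF, 0 °C; then BrCCl2CCl2Br, −78 °C → rt
Reagents that add atoms: 1,2-dibromo-1,1,2,2-tetrachloroethane, BrC(Cl)(Cl)C(Cl)(Cl)Br
Why: Directed ortho-metalation: the chelating OCH2OCH3 group, reinforced by the neighbouring methoxy group, should steer lithiation to the carbon between them in preference to the carbon between the two methoxy groups, and the aryllithium takes bromine from the dibromide with loss of tetrachloroethene.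

Step 5
Reactants: 4 4,4,5,5-tetramethyl-2-(4-methylcyclohexa-1,3-dien-1-yl)-1,3,2-dioxaborolane; 8 2-bromo-1,5-dimethoxy-3-(methoxymethoxy)benzene; 9 methyllithium
Product: 11 2-[(1R,6R)-6-[2,4-dimethoxy-6-(methoxymethoxy)phenyl]-1,4-dimethylcyclohex-4-en-1-yl]-4,4,5,5-tetramethyl-1,3,2-dioxaborolane (boron cis to aryl; methyl trans to aryl), via lithium borate complex 10 (not isolated)
Conditions: 9 (low-halide, Et2O), THF, 0 °C → rt; then 8, Pd(OAc)2 (5 mol %), MandyPhos (6 mol %), KOTf, THF, 60 °C
Reagents that add atoms: none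
Why: Proposed new method: oxidative addition of 8 to zerovalent palladium gives a cationic arylpalladium (bromide removed as KBr by KOTf) that binds the C1=C6 alkene of borate 10 and triggers 1,2-migration of methyl from boron to C1 anti to the metal; the resulting allylpalladium reductively eliminates at C6 with retention, so methyl and aryl end up trans and boron cis to aryl. The closest known reaction is the enantioselective Pd(OAc)2/MandyPhos conjunctive cross-coupling of alkenylboron ate complexes with aryl electrophiles, including methyl migration and tertiary boronic ester formation, which has not been shown for a cyclic dienyl boronate or for a 2,6-dialkoxyaryl bromide. No ring is closed; C6 is set by the alkene face that the chiral ligand lets palladium occupy (the ligand antipode is chosen for the 1R,6R product), and C1 follows stereospecifically from the anti-periplanar shift. The step needs 1,2- instead of 1,4-addition, which the fully substituted C4 terminus should secure because aryl transfer there would build a quaternary centre; it also needs conjunctive coupling to outrun direct Suzuki-type transfer of the dienyl group and β-hydride loss, which the strongly binding conjugated diene, the four-coordinate pinacol borate and the halide scavenger are meant to favour.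

Step 6
Reactants: 11 2-[(1R,6R)-6-[2,4-dimethoxy-6-(methoxymethoxy)phenyl]-1,4-dimethylcyclohex-4-en-1-yl]-4,4,5,5-tetramethyl-1,3,2-dioxaborolane
Product: 14 2-[(1R,6R)-1-ethenyl-1,4-dimethylcyclohex-4-en-6-yl]-1,5-dimethoxy-3-(methoxymethoxy)benzene (vinyl cis to aryl), via vinyl borate complex 12 (not isolated), via iodo boronic ester 13 (not isolated)
Conditions: CH2=CHLi (from Sn(CH=CH2)4, n-BuLi), THF, −78 °C → rt; then I2, MeOH, −78 °C; then NaOMe, MeOH, −78 °C → rt
Reagents that add atoms: vinyllithium, [Li]C=C, made in the flask from tetravinylstannane, C=C[Sn](C=C)(C=C)C=C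
Why: Zweifel olefination: iodine activates the vinyl group of the four-coordinate borate, C1 migrates from boron to carbon with retention of configuration, and methoxide-triggered anti elimination of boron and iodide releases the terminal alkene, a sequence established for tertiary pinacol boronic esters and vinyllithium; C6 is not involved.

Step 7
Reactants: 15 5,7-dimethoxy-2H-chromen-2-one (citropten)
Product: 16 8-iodo-5,7-dimethoxy-2H-chromen-2-one
Conditions: NIS, CF3CO2H (cat.), MeCN, rt
Reagents that add atoms: N-iodosuccinimide, O=C1CCC(=O)N1I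
Why: Electrophilic aromatic iodination: C8 is ortho and para to the two methoxy groups and flanked only by one of them and the ring oxygen, so it should be attacked in preference to the more crowded C6 and to C3 of the deactivated pyranone.

Step 8
Reactants: 14 2-[(1R,6R)-1-ethenyl-1,4-dimethylcyclohex-4-en-6-yl]-1,5-dimethoxy-3-(methoxymethoxy)benzene; 16 8-iodo-5,7-dimethoxy-2H-chromen-2-one
Product: 17 8-[(E)-2-[(1R,6R)-6-[2,4-dimethoxy-6-(methoxymethoxy)phenyl]-1,4-dimethylcyclohex-4-en-1-yl]ethenyl]-5,7-dimethoxy-2H-chromen-2-one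
Conditions: Pd(OAc)2 (10 mol %), n-Bu4NCl, NaHCO3, DMF, 90 °C
Reagents that add atoms: none
Why: Mizoroki–Heck reaction under Jeffery conditions: arylpalladium from 16 adds its aryl group to the unsubstituted vinyl terminus, and because C1 is quaternary the only syn β-hydrogens are benzylic, so elimination can give only the (E)-styrene, as in the known couplings of iodocoumarins with 2-methylbut-3-en-2-ol; the trisubstituted ring alkene and the stereocentres are untouched.

Step 9
Reactants: 17 8-[(E)-2-[(1R,6R)-6-[2,4-dimethoxy-6-(methoxymethoxy)phenyl]-1,4-dimethylcyclohex-4-en-1-yl]ethenyl]-5,7-dimethoxy-2H-chromen-2-one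
Product: 18 8-[(E)-2-[(1R,6R)-6-(2-hydroxy-4,6-dimethoxyphenyl)-1,4-dimethylcyclohex-4-en-1-yl]ethenyl]-5,7-dimethoxy-2H-chromen-2-one
Conditions: ZnBr2, n-PrSH, CH2Cl2, 0 °C
Reagents that add atoms: none
Why: Lewis-acid-assisted acetal cleavage: ZnBr2 ionises the methoxymethyl ether and the thiol captures the methoxymethyl cation, so no protic mineral acid is present that could drive the freed phenol to add across the C4=C5 alkene (the cannabidiol-type ether closure), and lactone, styrene and methyl ethers should remain.

Step 10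
Reactants: 18 8-[(E)-2-[(1R,6R)-6-(2-hydroxy-4,6-dimethoxyphenyl)-1,4-dimethylcyclohex-4-en-1-yl]ethenyl]-5,7-dimethoxy-2H-chromen-2-one
Product: 20 8-[(E)-2-[(1R,6R)-6-(3-formyl-2-hydroxy-4,6-dimethoxyphenyl)-1,4-dimethylcyclohex-4-en-1-yl]ethenyl]-5,7-dimethoxy-2H-chromen-2-one, via hydroxymethyl phenol 19 (not isolated)
Conditions: MgCl2, Et3N, (CH2O)n, MeCN, reflux
Reagents that add atoms: paraformaldehyde (reacting as formaldehyde), C=O
Why: Casnati–Skattebøl ortho-formylation: the magnesium phenoxide delivers formaldehyde only to the one free ortho position and a second formaldehyde oxidises the resulting benzylic alkoxide by hydride transfer, while the non-phenolic coumarin ring and the alkenes should not react under these weakly basic conditions.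

Step 11
Reactants: 20 8-[(E)-2-[(1R,6R)-6-(3-formyl-2-hydroxy-4,6-dimethoxyphenyl)-1,4-dimethylcyclohex-4-en-1-yl]ethenyl]-5,7-dimethoxy-2H-chromen-2-one
Product: 22 8-[(E)-2-[(1R,6R)-6-(5,7-dimethoxy-2-oxo-2H-chromen-8-yl)-1,4-dimethylcyclohex-4-en-1-yl]ethenyl]-5,7-dimethoxy-2H-chromen-2-one (the target), via hydroxycinnamate ester 21 (not isolated)
Conditions: Ph3P=CHCO2Et, PhNEt2, 190 °C
Reagents that add atoms: ethyl (triphenylphosphoranylidene)acetate, CCOC(=O)C=P(c1ccccc1)(c1ccccc1)c1ccccc1
Why: Wittig olefination followed by lactonisation: the stabilised ylide gives the 2-hydroxycinnamate, which at this temperature equilibrates to the Z isomer and closes by intramolecular transesterification, the standard conversion of 2-hydroxy-4,6-dimethoxybenzaldehydes into 5,7-dimethoxycoumarins; both stereocentres lie far from any acidic position.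

Compound list
1 | 4-methylcyclohex-2-en-1-one (racemic) | CC1CCC(=O)C=C1 | starting material
2 | 4-methylcyclohexa-1,3-dien-1-yl trifluoromethanesulfonate | CC1=CC=C(OS(=O)(=O)C(F)(F)F)CC1 | intermediate
3 | bis(pinacolato)diboron | CC1(C)OB(OC1(C)C)B1OC(C)(C)C(C)(C)O1 | starting material
4 | 4,4,5,5-tetramethyl-2-(4-methylcyclohexa-1,3-dien-1-yl)-1,3,2-dioxaborolane | CC1=CC=C(B2OC(C)(C)C(C)(C)O2)CC1 | intermediate
5 | 3,5-dimethoxyphenol | COc1cc(O)cc(OC)c1 | starting material
6 | 1,3-dimethoxy-5-(methoxymethoxy)benzene | COCOc1cc(OC)cc(OC)c1 | intermediate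
7 | [2,4-dimethoxy-6-(methoxymethoxy)phenyl]lithium | [Li]c1c(OC)cc(OC)cc1OCOC | intermediate (not isolated)
8 | 2-bromo-1,5-dimethoxy-3-(methoxymethoxy)benzene | COCOc1cc(OC)cc(OC)c1Br | intermediate
9 | methyllithium | [Li]C | starting material
10 | lithium methyl(4-methylcyclohexa-1,3-dien-1-yl)(pinacolato)borate | [Li+].C[B-]1(OC(C)(C)C(C)(C)O1)C1=CC=C(C)CC1 | intermediate (not isolated)
11 | 2-[(1R,6R)-6-[2,4-dimethoxy-6-(methoxymethoxy)phenyl]-1,4-dimethylcyclohex-4-en-1-yl]-4,4,5,5-tetramethyl-1,3,2-dioxaborolane (boron cis to aryl, methyl trans to aryl) | CC1(C)OB(OC1(C)C)[C@@]1(C)CCC(C)=C[C@H]1c1c(OC)cc(OC)cc1OCOC | intermediate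
12 | lithium [(1R,6R)-6-[2,4-dimethoxy-6-(methoxymethoxy)phenyl]-1,4-dimethylcyclohex-4-en-1-yl](ethenyl)(pinacolato)borate | [Li+].C=C[B-]1(OC(C)(C)C(C)(C)O1)[C@@]1(C)CCC(C)=C[C@H]1c1c(OC)cc(OC)cc1OCOC | intermediate (not isolated)
13 | 2-[1-[(1R,6R)-6-[2,4-dimethoxy-6-(methoxymethoxy)phenyl]-1,4-dimethylcyclohex-4-en-1-yl]-2-iodoethyl]-4,4,5,5-tetramethyl-1,3,2-dioxaborolane (either epimer at the CH–B carbon) | CC1(C)OB(OC1(C)C)C(CI)[C@@]1(C)CCC(C)=C[C@H]1c1c(OC)cc(OC)cc1OCOC | intermediate (not isolated)
14 | 2-[(1R,6R)-1-ethenyl-1,4-dimethylcyclohex-4-en-6-yl]-1,5-dimethoxy-3-(methoxymethoxy)benzene (vinyl cis to aryl) | C=C[C@@]1(C)CCC(C)=C[C@H]1c1c(OC)cc(OC)cc1OCOC | intermediate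
15 | 5,7-dimethoxy-2H-chromen-2-one (citropten) | COc1cc(OC)c2ccc(=O)oc2c1 | starting material
16 | 8-iodo-5,7-dimethoxy-2H-chromen-2-one | COc1cc(OC)c2ccc(=O)oc2c1I | intermediate
17 | 8-[(E)-2-[(1R,6R)-6-[2,4-dimethoxy-6-(methoxymethoxy)phenyl]-1,4-dimethylcyclohex-4-en-1-yl]ethenyl]-5,7-dimethoxy-2H-chromen-2-one | COc1cc(OC)c2ccc(=O)oc2c1/C=C/[C@@]1(C)CCC(C)=C[C@H]1c1c(OC)cc(OC)cc1OCOC | intermediate
18 | 8-[(E)-2-[(1R,6R)-6-(2-hydroxy-4,6-dimethoxyphenyl)-1,4-dimethylcyclohex-4-en-1-yl]ethenyl]-5,7-dimethoxy-2H-chromen-2-one | COc1cc(OC)c2ccc(=O)oc2c1/C=C/[C@@]1(C)CCC(C)=C[C@H]1c1c(OC)cc(OC)cc1O | intermediate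
19 | 8-[(E)-2-[(1R,6R)-6-[2-hydroxy-3-(hydroxymethyl)-4,6-dimethoxyphenyl]-1,4-dimethylcyclohex-4-en-1-yl]ethenyl]-5,7-dimethoxy-2H-chromen-2-one (present as its magnesium salt) | COc1cc(OC)c2ccc(=O)oc2c1/C=C/[C@@]1(C)CCC(C)=C[C@H]1c1c(OC)cc(OC)c(CO)c1O | intermediate (not isolated)
20 | 8-[(E)-2-[(1R,6R)-6-(3-formyl-2-hydroxy-4,6-dimethoxyphenyl)-1,4-dimethylcyclohex-4-en-1-yl]ethenyl]-5,7-dimethoxy-2H-chromen-2-one | COc1cc(OC)c2ccc(=O)oc2c1/C=C/[C@@]1(C)CCC(C)=C[C@H]1c1c(OC)cc(OC)c(C=O)c1O | intermediate
21 | ethyl 3-[2-hydroxy-4,6-dimethoxy-3-[(1R,6R)-1-[(E)-2-(5,7-dimethoxy-2-oxo-2H-chromen-8-yl)ethenyl]-1,4-dimethylcyclohex-4-en-6-yl]phenyl]prop-2-enoate (E/Z mixture at the new alkene) | COc1cc(OC)c2ccc(=O)oc2c1/C=C/[C@@]1(C)CCC(C)=C[C@H]1c1c(OC)cc(OC)c(C=CC(=O)OCC)c1O | intermediate (not isolated)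
22 | 8-[(E)-2-[(1R,6R)-6-(5,7-dimethoxy-2-oxo-2H-chromen-8-yl)-1,4-dimethylcyclohex-4-en-1-yl]ethenyl]-5,7-dimethoxy-2H-chromen-2-one | COc1cc(OC)c2ccc(=O)oc2c1/C=C/[C@@]1(C)CCC(C)=C[C@H]1c1c(OC)cc(OC)c2ccc(=O)oc12 | target

Total step count: 11. Longest linear sequence: 8 steps (steps 1, 2, 5, 6, 8, 9, 10, 11 from 1; equally steps 3, 4, 5, 6, 8, 9, 10, 11 from 5).

Steps most likely to fail

Step 5 (the proposed new method). The coupling may fail in several ways: direct transfer of the dienyl group to palladium, arylation at C4, β-hydride loss from the allylpalladium intermediate, slow oxidative addition of the hindered electron-rich bromide, or poor facial selectivity. The fallback builds ring A by a catalytic enantioselective Diels–Alder reaction, all of it known chemistry, and sets out from 6.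
- Lithiation of 6 as in step 4 (via 7) and a DMF quench should give 2,4-dimethoxy-6-(methoxymethoxy)benzaldehyde F1.
- Claisen–Schmidt condensation with acetone (NaOH, H2O/acetone) should give the (E)-enone F2.
- Wittig methylenation (Ph3P=CH2, THF) should give the (E)-1-aryl-3-methylbuta-1,3-diene F3.
- Cycloaddition of F3 with methacrolein, catalysed by a chiral oxazaborolidinium triflimide (protonated o-tolyl oxazaborolidine from diphenylprolinol, CH2Cl2, −78 °C), should give the cyclohexenecarbaldehyde F4. The aryl and methyl groups of the diene direct the regiochemistry, the endo transition state places formyl cis to aryl, and the catalyst antipode is chosen for the configuration of 14.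
- Wittig methylenation of F4 comes back to the route at 14, so steps 5 and 6 are both bypassed.

Step 6. The crowded tertiary boronic ester may not bind vinyllithium, the borate may revert before migration, or the electron-rich arene may be iodinated. The fallback sets out from 11 and adds the two carbons one at a time.
- Matteson homologation with chloromethyllithium (BrCH2Cl, n-BuLi, THF, −78 °C → rt), a smaller and more reactive nucleophile, should give the homologated primary boronic ester F5 with retention at C1.
- Oxidation (NaOH, H2O2, THF, 0 °C) should give the neopentyl-type primary alcohol F6.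
- Dess–Martin oxidation gives aldehyde F4, the same aldehyde as in the first fallback.
- Wittig methylenation (Ph3P=CH2) comes back to the route at 14.

Step 8. Carbopalladation of the neopentyl-type vinyl group by the hindered, electron-rich arylpalladium may be too slow, so that reductive deiodination of 16 or catalyst decay takes over. The fallback sets out from 14 and makes the aryl–alkenyl bond by Suzuki–Miyaura coupling instead.
- Cross-metathesis of 14 with vinylboronic acid pinacol ester (second-generation Hoveyda–Grubbs catalyst, CH2Cl2, reflux) should give the (E)-alkenyl boronate F7; the trisubstituted ring alkene is inert.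
- Coupling of F7 with 16 (Pd(OAc)2, SPhos, K3PO4, dioxane/H2O, 80 °C) comes back to the route at 17 with the E geometry retained.

Further compounds
F1 | step 5 | 2,4-dimethoxy-6-(methoxymethoxy)benzaldehyde | COCOc1cc(OC)cc(OC)c1C=O
F2 | step 5 | (E)-4-[2,4-dimethoxy-6-(methoxymethoxy)phenyl]but-3-en-2-one | CC(=O)/C=C/c1c(OC)cc(OC)cc1OCOC
F3 | step 5 | 1,5-dimethoxy-3-(methoxymethoxy)-2-[(E)-3-methylbuta-1,3-dien-1-yl]benzene | C=C(C)/C=C/c1c(OC)cc(OC)cc1OCOC
F4 | step 5 | 6-[2,4-dimethoxy-6-(methoxymethoxy)phenyl]-1,4-dimethylcyclohex-4-ene-1-carbaldehyde (formyl cis to aryl; same spatial arrangement as 14) | O=C[C@@]1(C)CCC(C)=C[C@H]1c1c(OC)cc(OC)cc1OCOC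
F5 | step 6 | 2-[[6-[2,4-dimethoxy-6-(methoxymethoxy)phenyl]-1,4-dimethylcyclohex-4-en-1-yl]methyl]-4,4,5,5-tetramethyl-1,3,2-dioxaborolane (same spatial arrangement as 11) | CC1(C)OB(C[C@@]2(C)CCC(C)=C[C@H]2c2c(OC)cc(OC)cc2OCOC)OC1(C)C
F6 | step 6 | [6-[2,4-dimethoxy-6-(methoxymethoxy)phenyl]-1,4-dimethylcyclohex-4-en-1-yl]methanol (same spatial arrangement as 11) | OC[C@@]1(C)CCC(C)=C[C@H]1c1c(OC)cc(OC)cc1OCOC
F7 | step 8 | 2-[(E)-2-[6-[2,4-dimethoxy-6-(methoxymethoxy)phenyl]-1,4-dimethylcyclohex-4-en-1-yl]ethenyl]-4,4,5,5-tetramethyl-1,3,2-dioxaborolane (same spatial arrangement as 14) | CC1(C)OB(/C=C/[C@@]2(C)CCC(C)=C[C@H]2c2c(OC)cc(OC)cc2OCOC)OC1(C)C
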